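**Assumption:** the SMILES is taken as authoritative for absolute configuration; it corresponds to (1R,3aR,4R,5S,7aS)-3-ethyl-1,4,5,7-tetramethyl-5-[(1E,3E)-2-methyl-4-phenylbuta-1,3-dienyl]-3a,4,5,7a-tetrahydro-1H-indene-4-carboxylic acid. This is a paper design; no step has been run.

## Retrosynthetic overview

1. Target acid ⇐ its 2-(trimethylsilyl)ethyl (TMSE) ester by fluoride cleavage, which works regardless of the steric hindrance at the quaternary carboxyl carbon.
2. TMSE ester ⇐ type-1 intramolecular Diels–Alder (IMDA) of a linear (2E,4Z,6S,7E,9E,11E,13E)-hexaenoate. The cyclopentene and cyclohexene close in the same step, and the four ring stereocentres are relayed from the single C6 stereocentre.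
3. Linear hexaenoate ⇐ C5–C6 disconnection at the lone sp3 stereocentre: proposed Ni–H enantioselective Markovnikov hydroalkenylation of the terminal diene of an all-E phenylpentaene with a (Z)-dienyl boronate.
4. Phenylpentaene ⇐ acrolein by three formyl-ylide Wittig homologations and a benzylphosphonate HWE.
5. (Z)-Dienyl boronate ⇐ propargyl alcohol by Cu-catalysed anti-ethylmagnesiation/iodination, oxidation, Wittig and Miyaura borylation.

## Route

**Step 1**
Reactants: 1 acrolein; 2 2-(triphenylphosphoranylidene)propanal
Product: 3 (E)-2-methylpenta-2,4-dienal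
Conditions: CH2Cl2, BHT, 0 °C → rt; used as a solution
Reagents that add atoms: 2-(triphenylphosphoranylidene)propanal, CC(C=O)=P(c1ccccc1)(c1ccccc1)c1ccccc1
Why: Wittig olefination with a formyl-stabilised ylide gives the (E)-2-methyl enal, and the α-branched dienal product is much less electrophilic than acrolein, so homologation stops after one unit.

**Step 2**
Reactants: 3 (E)-2-methylpenta-2,4-dienal; 2 2-(triphenylphosphoranylidene)propanal
Product: 4 (2E,4E)-2,4-dimethylhepta-2,4,6-trienal
Conditions: PhMe, BHT, 90 °C
Reagents that add atoms: 2-(triphenylphosphoranylidene)propanal, CC(C=O)=P(c1ccccc1)(c1ccccc1)c1ccccc1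
Why: Second stabilised-ylide Wittig homologation, E-selective for the new trisubstituted alkene.

**Step 3**
Reactants: 4 (2E,4E)-2,4-dimethylhepta-2,4,6-trienal; 2 2-(triphenylphosphoranylidene)propanal
Product: 5 (2E,4E,6E)-2,4,6-trimethylnona-2,4,6,8-tetraenal
Conditions: PhMe, BHT, 100 °C, dark
Reagents that add atoms: 2-(triphenylphosphoranylidene)propanal, CC(C=O)=P(c1ccccc1)(c1ccccc1)c1ccccc1
Why: Third stabilised-ylide Wittig homologation, again E-selective.

**Step 4**
Reactants: 5 (2E,4E,6E)-2,4,6-trimethylnona-2,4,6,8-tetraenal; 6 diethyl benzylphosphonate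
Product: 7 [(1E,3E,5E,7E)-3,5,7-trimethyldeca-1,3,5,7,9-pentaen-1-yl]benzene
Conditions: NaH, THF, 0 °C → rt, dark
Reagents that add atoms: diethyl benzylphosphonate, CCOP(=O)(Cc1ccccc1)OCC
Why: Horner–Wadsworth–Emmons olefination with a benzylic phosphonate gives the (E)-styryl terminus.

**Step 5**
Reactants: 8 propargyl alcohol; 9 ethylmagnesium bromide; 10 iodine
Product: 11 (Z)-2-ethyl-3-iodoprop-2-en-1-ol (I cis to CH2OH)
Conditions: EtMgBr (3 equiv), CuI (10 mol %), THF, −10 °C → rt; then I2, −78 °C → rt
Reagents that add atoms: ethylmagnesium bromide, CC[Mg]Br; iodine, II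
Why: Cu-catalysed alkoxide-directed anti-carbomagnesiation of propargyl alcohol puts Et on C2 and Mg on C3 cis to CH2O in a five-membered chelate, and iodinolysis with retention gives the Z vinyl iodide.

**Step 6**
Reactants: 11 (Z)-2-ethyl-3-iodoprop-2-en-1-ol
Product: 12 (Z)-2-ethyl-3-iodoprop-2-enal
Conditions: MnO2, CH2Cl2, rt, dark; used at once
Reagents that add atoms: none
Why: Neutral MnO2 oxidation of the allylic alcohol leaves the Z C–I geometry intact.

**Step 7**
Reactants: 13 2-bromopropanoyl bromide; 14 2-(trimethylsilyl)ethanol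
Product: 15 2-(trimethylsilyl)ethyl 2-bromopropanoate (racemic)
Conditions: pyridine, CH2Cl2, 0 °C → rt
Reagents that add atoms: 2-(trimethylsilyl)ethanol, C[Si](C)(C)CCO
Why: Simple acylation of the alcohol by the acid bromide.

**Step 8**
Reactants: 15 2-(trimethylsilyl)ethyl 2-bromopropanoate; 16 triphenylphosphine
Product: 17 2-(trimethylsilyl)ethyl 2-(triphenylphosphoranylidene)propanoate
Conditions: PPh3, PhMe, 80 °C; then 1 M NaOH, CH2Cl2, 0 °C
Reagents that add atoms: triphenylphosphine, c1ccc(cc1)P(c1ccccc1)c1ccccc1
Why: SN2 quaternisation of the α-bromo ester followed by deprotonation gives the stabilised ylide.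

**Step 9**
Reactants: 12 (Z)-2-ethyl-3-iodoprop-2-enal; 17 2-(trimethylsilyl)ethyl 2-(triphenylphosphoranylidene)propanoate
Product: 18 2-(trimethylsilyl)ethyl (2E,4Z)-4-ethyl-5-iodo-2-methylpenta-2,4-dienoate
Conditions: CH2Cl2, rt → 40 °C, dark
Reagents that add atoms: ylide 17, CC(C(=O)OCC[Si](C)(C)C)=P(c1ccccc1)(c1ccccc1)c1ccccc1
Why: Stabilised-ylide Wittig gives the (2E)-2-methyl enoate, with the vinyl iodide and its Z geometry as spectators.

**Step 10**
Reactants: 18 iodo-dienoate; 19 bis(pinacolato)diboron
Product: 20 2-(trimethylsilyl)ethyl (2E,4Z)-4-ethyl-2-methyl-5-(4,4,5,5-tetramethyl-1,3,2-dioxaborolan-2-yl)penta-2,4-dienoate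
Conditions: B2pin2, PdCl2(PPh3)2 (3 mol %), PPh3, KOPh, PhMe, 50 °C
Reagents that add atoms: bis(pinacolato)diboron, CC1(C)OB(OC1(C)C)B1OC(C)(C)C(C)(C)O1
Why: Miyaura borylation of an alkenyl iodide proceeds with retention of alkene geometry.

**Step 11 (key new step)**
Reactants: 7 phenylpentaene; 20 (Z)-dienyl boronate (1.3 equiv)
Product: 21 2-(trimethylsilyl)ethyl (2E,4Z,6S,7E,9E,11E,13E)-4-ethyl-2,6,8,10,12-pentamethyl-14-phenyltetradeca-2,4,7,9,11,13-hexaenoate
Conditions: Ni(cod)2 (10 mol %), bulky chiral monodentate spiro-phosphoramidite L* (12 mol %), MeOH/THF 1:4, 25 °C, dark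
Reagents that add atoms: boronate 20, C[Si](C)(C)CCOC(=O)/C(C)=C/C(CC)=C\B1OC(C)(C)C(C)(C)O1 (MeOH supplies only H)
Why: Proposed new method: Ni(0)/chiral-phosphoramidite enantioselective Markovnikov 1,2-hydroalkenylation of the terminal diene of a conjugated pentaene with an enoate-bearing (Z)-alkenyl boronate — MeOH protonates the Ni(0)–diene complex at the terminal CH2 (creating the C6 methyl) to give a syn-η3-allyl–Ni–OMe, the alkenyl–Bpin transmetalates through Ni–OMe with retention of Z geometry, and ligand-controlled C(sp3)–C(sp2) reductive elimination at the less substituted CH(CH3) allyl terminus forms C5–C6 and sets C6 as S (ligand antipode chosen by assay), keeping the 7E alkene because the syn-allyl is both kinetic and thermodynamic; the bulky monodentate ligand is intended to make reductive elimination faster than η3–η1–η3 migration of Ni along the polyene; closest known reaction type is Ni(0)-catalysed enantioselective hydroarylation/hydroalkenylation of 1-aryl-1,3-dienes and styrenes with organoboron reagents in alcohol, not shown on extended polyenes or with trisubstituted (Z)-dienyl boronates.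

**Step 12**
Reactants: 21 linear hexaenoate
Product: 22 2-(trimethylsilyl)ethyl (1R,3aR,4R,5S,7aS)-3-ethyl-1,4,5,7-tetramethyl-5-[(1E,3E)-2-methyl-4-phenylbuta-1,3-dienyl]-3a,4,5,7a-tetrahydro-1H-indene-4-carboxylate
Conditions: PhMe (0.01 M), BHT, 85 °C, degassed, dark
Reagents that add atoms: none
Why: Type-1 intramolecular Diels–Alder of the C7–C10 diene with the C2=C3 enoate through the C4=C5–C6 tether: C6–H eclipses the diene (A1,3 strain with the C8 methyl) so the dienophile adds anti to the C6 methyl, the ester-endo/tether-exo transition state gives the trans ring fusion, and suprafacial addition of the E-enoate to the E,E-diene places the two quaternary methyls cis.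

**Step 13**
Reactants: 22 TMSE ester
Product: 23 zyggomphic acid B
Conditions: TBAF, THF, 0 °C → rt
Reagents that add atoms: none
Why: Fluoride attack at silicon triggers β-elimination of ethylene and TMSF, freeing the carboxylate without nucleophilic attack at the hindered quaternary carbonyl and without touching the alkenes or stereocentres.

## Compound list

1 | acrolein | C=CC=O | starting material
2 | 2-(triphenylphosphoranylidene)propanal | CC(C=O)=P(c1ccccc1)(c1ccccc1)c1ccccc1 | starting material
3 | (E)-2-methylpenta-2,4-dienal | O=C/C(C)=C/C=C | intermediate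
4 | (2E,4E)-2,4-dimethylhepta-2,4,6-trienal | O=C/C(C)=C/C(C)=C/C=C | intermediate
5 | (2E,4E,6E)-2,4,6-trimethylnona-2,4,6,8-tetraenal | O=C/C(C)=C/C(C)=C/C(C)=C/C=C | intermediate
6 | diethyl benzylphosphonate | CCOP(=O)(Cc1ccccc1)OCC | starting material
7 | [(1E,3E,5E,7E)-3,5,7-trimethyldeca-1,3,5,7,9-pentaen-1-yl]benzene | C=C/C=C(C)/C=C(C)/C=C(C)/C=C/c1ccccc1 | intermediate
8 | propargyl alcohol | C#CCO | starting material
9 | ethylmagnesium bromide | CC[Mg]Br | starting material
10 | iodine | II | starting material
11 | (Z)-2-ethyl-3-iodoprop-2-en-1-ol | OC/C(CC)=C\I | intermediate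
12 | (Z)-2-ethyl-3-iodoprop-2-enal | O=C/C(CC)=C\I | intermediate
13 | 2-bromopropanoyl bromide | CC(Br)C(=O)Br | starting material
14 | 2-(trimethylsilyl)ethanol | C[Si](C)(C)CCO | starting material
15 | 2-(trimethylsilyl)ethyl 2-bromopropanoate (racemic) | CC(Br)C(=O)OCC[Si](C)(C)C | intermediate
16 | triphenylphosphine | c1ccc(cc1)P(c1ccccc1)c1ccccc1 | starting material
17 | 2-(trimethylsilyl)ethyl 2-(triphenylphosphoranylidene)propanoate | CC(C(=O)OCC[Si](C)(C)C)=P(c1ccccc1)(c1ccccc1)c1ccccc1 | intermediate
18 | 2-(trimethylsilyl)ethyl (2E,4Z)-4-ethyl-5-iodo-2-methylpenta-2,4-dienoate | C[Si](C)(C)CCOC(=O)/C(C)=C/C(CC)=C\I | intermediate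
19 | bis(pinacolato)diboron | CC1(C)OB(OC1(C)C)B1OC(C)(C)C(C)(C)O1 | starting material
20 | 2-(trimethylsilyl)ethyl (2E,4Z)-4-ethyl-2-methyl-5-(pinacolboryl)penta-2,4-dienoate | C[Si](C)(C)CCOC(=O)/C(C)=C/C(CC)=C\B1OC(C)(C)C(C)(C)O1 | intermediate
21 | 2-(trimethylsilyl)ethyl (2E,4Z,6S,7E,9E,11E,13E)-4-ethyl-2,6,8,10,12-pentamethyl-14-phenyltetradeca-2,4,7,9,11,13-hexaenoate | C[Si](C)(C)CCOC(=O)/C(C)=C/C(CC)=C\[C@@H](C)/C=C(C)/C=C(C)/C=C(C)/C=C/c1ccccc1 | intermediate
22 | TMSE ester of zyggomphic acid B (1R,3aR,4R,5S,7aS) | CCC1=C[C@@H](C)[C@@H]2C(C)=C[C@](C)(/C=C(C)/C=C/c3ccccc3)[C@](C)(C(=O)OCC[Si](C)(C)C)[C@@H]12 | intermediate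
23 | zyggomphic acid B | CCC1=C[C@@H](C)[C@@H]2C(C)=C[C@](C)(/C=C(C)/C=C/c3ccccc3)[C@](C)(C(=O)O)[C@@H]12 | target

## Totals and risk

Total steps: 13. Longest linear sequence: 7 (steps 1–4, 11–13; equally steps 5, 6, 9, 10, 11–13).

Steps most likely to fail:

1. **Step 11 (proposed new Ni–H hydroalkenylation).** Risks are Ni migration along the polyene (coupling at a remote or benzylic position, E/Z scrambling), slow transmetalation of the hindered electron-poor alkenyl boronate, and low ee. Fallback with known chemistry: make 21 by a chiral-pool route. Roche ester supplies C6. One arm goes to the methyl alkyne (Corey–Fuchs/MeI), then Cp2Zr(H)Cl/I2 to the (E)-vinyl iodide, then Negishi coupling with the trienyl alane from Zr-catalysed carboalumination of the corresponding phenyl dienyne. The other arm is oxidised to the aldehyde and taken through a Z-selective Still–Gennari olefination (bis(trifluoroethyl) 2-phosphonobutanoate), DIBAL/MnO2 and Wittig with 17.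

2. **Step 12 (IMDA).** Risks are incomplete trans/cis-fusion or facial selectivity when two adjacent quaternary centres form, or a competing [1,5]-H shift in the (Z)-dienoate if forcing temperatures are needed. Fallback: change the dienophile and activation mode. Convert the ester of 21 to the (2E,4Z)-dienal (DIBAL, then MnO2), run the cycloaddition at or below 0 °C under Me2AlCl or imidazolidinone-iminium catalysis, and finish with Pinnick oxidation of the neopentyl aldehyde to the acid.

3. **Step 3 (third formyl-ylide homologation; also applies to handling of 3–5 and 7).** Risks are low electrophilicity of the vinylogous enal and polyene decomposition or isomerisation on prolonged heating. Fallback: assemble 7 from the phenyl end by iterative Zr-catalysed methylalumination/iodination and Sonogashira/desilylation cycles starting from (E)-1-phenylbut-1-en-3-yne, ending with a Pd-catalysed Negishi coupling of the final alkenylalane with vinyl bromide.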